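**Retrosynthetic overview**
1. The target is (−)-epiafzelechin 3-O-gallate-(4β→6)-(−)-epicatechin 3-O-gallate. It is traced back through global hydrogenolysis (13 benzyl ethers, one C8–Br) to the interflavan C4–C6 bond, which is cut into a C4-alkoxy upper-unit gallate (electrophile) and 8-bromo-epicatechin gallate (nucleophile, C8 blocked).
2. Ring C of the upper unit is cut at C3–C4 and O1–C8a at once: a [3+3] annulation of the enolate of an α-carbamoyloxy aryl ketone (O1 and C3) with 2-bromo-4,6-bis(benzyloxy)benzyl bromide (C4 and C8a) gives the enol carbamate of the flavan-3-one.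
3. Enabling feature: in ring C the atoms O1–C2(aryl)–C3(O) are the enol form of an α-oxygenated aryl ketone (a 1,3-O,C-dinucleophile), while C4 and the ring A carbon C8a ortho to it form an ortho-halobenzyl 1,3-dielectrophile. The C4–H2 group of the annulation product stays activated by O1 and the two ring A oxygens for later oxidation.
4. Stereocentres: C2/C3 of the upper unit by hydrogenation of the racemising flavan-3-one with dynamic kinetic resolution (2R,3R, cis); C4 by DDQ oxidation and trans arylation (4β); the lower unit from (−)-epicatechin.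
5. Order of ring formation: rings A and B of both units are bought as arenes or with epicatechin; the only ring built is the upper ring C (step 6).

Key step: step 6

Assumptions (chemistry): compounds 1, 6, 16 and 18 are taken as commercial. The sense of induction in step 8 is assigned by analogy with the hydrogenation of 2-substituted cyclohexanones under dynamic kinetic resolution; should a pilot run give the antipode, the mirror-image catalyst is used.

**Step 1**
Reactants: 1 1,3-bis(benzyloxy)-5-bromobenzene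
Product: 3 2-bromo-4,6-bis(benzyloxy)benzaldehyde, via iminium salt 2 (not isolated)
Conditions: POCl3, DMF, 0 → 80 °C; then H2O, NaOAc
Reagents that add atoms: N,N-dimethylformamide CN(C)C=O; water O
Why: Vilsmeier–Haack formylation should occur para to one benzyloxy group at the position between Br and OBn, because the alternative site between the two benzyloxy groups is more hindered.

**Step 2**
Reactants: 3 2-bromo-4,6-bis(benzyloxy)benzaldehyde
Product: 4 [2-bromo-4,6-bis(benzyloxy)phenyl]methanol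
Conditions: NaBH4, THF/MeOH, 0 °C
Reagents that add atoms: none
Why: Borohydride reduction of an aryl aldehyde; aryl bromide and benzyl ethers are inert.

**Step 3**
Reactants: 4 [2-bromo-4,6-bis(benzyloxy)phenyl]methanol
Product: 5 1,5-bis(benzyloxy)-3-bromo-2-(bromomethyl)benzene (2-bromo-4,6-bis(benzyloxy)benzyl bromide), used crude at once
Conditions: PBr3, pyridine (cat.), CH2Cl2, 0 °C
Reagents that add atoms: phosphorus tribromide BrP(Br)Br
Why: Alcohol-to-bromide conversion through the phosphite ester (SN2), kept cold because the ortho/para-dialkoxybenzyl bromide ionises easily.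

**Step 4**
Reactants: 6 2-bromo-1-[4-(benzyloxy)phenyl]ethan-1-one
Product: 8 1-[4-(benzyloxy)phenyl]-2-hydroxyethan-1-one, via formate ester 7 (not isolated)
Conditions: HCO2Na, EtOH/H2O, reflux
Reagents that add atoms: sodium formate [Na+].[O-]C=O
Why: SN2 displacement of the phenacyl bromide by formate followed by solvolysis of the formate ester in the same pot is the classical route to α-hydroxy acetophenones.

**Step 5**
Reactants: 8 1-[4-(benzyloxy)phenyl]-2-hydroxyethan-1-one
Product: 9 2-[4-(benzyloxy)phenyl]-2-oxoethyl N,N-diethylcarbamate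
Conditions: Et2NCOCl, Et3N, DMAP (cat.), MeCN, 60 °C
Reagents that add atoms: N,N-diethylcarbamoyl chloride CCN(CC)C(Cl)=O
Why: DMAP-catalysed O-carbamoylation of the primary alcohol installs an O3 group that is base-stable, cannot migrate between the later enediol oxygens and is removable from an enol by MeLi.

**Step 6**
Reactants: 9 2-[4-(benzyloxy)phenyl]-2-oxoethyl N,N-diethylcarbamate; 5 2-bromo-4,6-bis(benzyloxy)benzyl bromide
Product: 11 5,7-bis(benzyloxy)-2-[4-(benzyloxy)phenyl]-4H-chromen-3-yl N,N-diethylcarbamate, via C-benzylated ketone 10 (not isolated)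
Conditions: NaN(SiMe3)2 (1.05 equiv), THF, −78 °C, then 5, −78 → 0 °C; then NaN(SiMe3)2 (1.05 equiv), CuI (10 mol %), 1,10-phenanthroline (20 mol %), toluene, 80 °C
Reagents that add atoms: none
Why: Proposed new method: the sodium enolate of 9 is C-benzylated by the SN2-active bromide 5 to give ketone 10 (bond C3–C4); the second base charge regenerates an enolate whose oxygen, after equilibration of the enolate geometry, sits six atoms from the aryl bromide, and monovalent copper (CuI/1,10-phenanthroline) joins them by oxidative addition to an aryl species of trivalent copper and C–O reductive elimination (bond O1–C8a), an Ullmann-type enolate O-arylation. The closest known reactions are the copper-catalysed domino C-benzylation/O-arylation of β-keto esters and 1,3-diketones with 2-bromobenzyl bromides to 4H-chromenes and the palladium- or copper-catalysed intramolecular O-arylation of ketone enolates; new here are the mono-ketone carrying an α-carbamoyloxy group and the one-pot sequence with two base charges. Ring C closes by a six-membered C–O ring closure in which the enolate oxygen is the only nucleophile within reach, since C-arylation would need a four-membered ring. No stereocentre remains in 11 (C3 of 10 becomes sp2), so no stereocontrol is required at this stage. The selectivities needed are C- over O-alkylation (sodium enolate in THF with a benzylic bromide), mono- over dialkylation (only one equivalent of base until 5 is consumed) and arylation of O1 instead of O3, which is secured because O3 is blocked as an N,N-diethylcarbamate that, unlike an ester or silyl group, should not shift to the neighbouring enolate oxygen, so the five-membered benzofuran closure is excluded.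

**Step 7**
Reactants: 11 5,7-bis(benzyloxy)-2-[4-(benzyloxy)phenyl]-4H-chromen-3-yl N,N-diethylcarbamate
Product: 13 rac-5,7-bis(benzyloxy)-2-[4-(benzyloxy)phenyl]chroman-3-one, via lithium enolate 12 (not isolated)
Conditions: MeLi, THF, −78 → 0 °C; then aq. NH4Cl, argon
Reagents that add atoms: none
Why: Addition–elimination of MeLi at the carbamate carbonyl (known cleavage of enol carbamates) releases the lithium enolate regiospecifically, and its protonation at C2 gives the racemic flavan-3-one.

**Step 8**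
Reactants: 13 rac-5,7-bis(benzyloxy)-2-[4-(benzyloxy)phenyl]chroman-3-one
Product: 14 (2R,3R)-5,7-bis(benzyloxy)-2-[4-(benzyloxy)phenyl]chroman-3-ol (tri-O-benzyl-(−)-epiafzelechin)
Conditions: trans-RuCl2[(S)-binap][(R,R)-dpen] (1 mol %), KOtBu (5 mol %), H2 (8 atm), iPrOH/THF, 25 °C, degassed
Reagents that add atoms: none
Why: Noyori-type asymmetric hydrogenation with dynamic kinetic resolution, as known for α-aryl and α-aryloxy cycloalkanones: base racemises C2 (α to the ketone, benzylic, α-aryloxy) faster than reduction, the catalyst selects the 2R ketone, and hydride enters trans to the C2 aryl group, so C3 is set cis to C2 (2R,3R).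

**Step 9**
Reactants: 14 (2R,3R)-5,7-bis(benzyloxy)-2-[4-(benzyloxy)phenyl]chroman-3-ol
Product: 15 (2R,3R,4S)-5,7-bis(benzyloxy)-2-[4-(benzyloxy)phenyl]-4-(2-ethoxyethoxy)chroman-3-ol (4β ether, trans to 3-OH)
Conditions: DDQ (2 equiv), 2-ethoxyethanol, CH2Cl2, rt
Reagents that add atoms: 2-ethoxyethanol CCOCCO
Why: DDQ benzylic oxidation (hydride abstraction at C4, cation stabilised by O1 and the 5,7-dialkoxy ring A) with capture by the alcohol trans to the C3 hydroxyl is the standard C4 activation of benzylated flavan-3-ols; the C4 configuration is erased again in step 14.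

**Step 10**
Reactants: 15 (2R,3R,4S)-4-(2-ethoxyethoxy) alcohol; 16 3,4,5-tris(benzyloxy)benzoic acid
Product: 17 (2R,3R,4S)-5,7-bis(benzyloxy)-2-[4-(benzyloxy)phenyl]-4-(2-ethoxyethoxy)chroman-3-yl 3,4,5-tris(benzyloxy)benzoate
Conditions: EDC·HCl, DMAP, CH2Cl2, rt
Reagents that add atoms: none
Why: Steglich esterification of the secondary alcohol with retention at C3; the 3-O-acyl group later directs the C4 arylation.

**Step 11**
Reactants: 18 (−)-epicatechin
Product: 19 (2R,3R)-5,7-bis(benzyloxy)-2-[3,4-bis(benzyloxy)phenyl]chroman-3-ol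
Conditions: BnBr (4.4 equiv), K2CO3, DMF, 0 °C → rt, argon
Reagents that add atoms: benzyl bromide BrCc1ccccc1
Why: Williamson etherification is selective for the four phenols over the much less acidic secondary alcohol, and the mild base at low temperature should avoid C2 epimerisation.

**Step 12**
Reactants: 19 tetra-O-benzyl-(−)-epicatechin
Product: 20 (2R,3R)-5,7-bis(benzyloxy)-2-[3,4-bis(benzyloxy)phenyl]-8-bromochroman-3-ol
Conditions: NBS (1.0 equiv), CH2Cl2, −78 °C → rt
Reagents that add atoms: N-bromosuccinimide O=C1CCC(=O)N1Br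
Why: Electrophilic aromatic bromination of 5,7-di-O-benzyl flavans is known to go selectively to C8, which leaves C6 as the only nucleophilic ring A position.

**Step 13**
Reactants: 20 8-bromo alcohol; 16 3,4,5-tris(benzyloxy)benzoic acid
Product: 21 (2R,3R)-5,7-bis(benzyloxy)-2-[3,4-bis(benzyloxy)phenyl]-8-bromochroman-3-yl 3,4,5-tris(benzyloxy)benzoate
Conditions: EDC·HCl, DMAP, CH2Cl2, rt
Reagents that add atoms: none
Why: Steglich esterification of the C3 alcohol, known for benzylated epicatechin, with retention of configuration.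

**Step 14**
Reactants: 17 upper-unit electrophile; 21 lower-unit nucleophile (3 equiv, excess recovered)
Product: 22 protected dimer: (2R,3R)-5,7-bis(benzyloxy)-2-[4-(benzyloxy)phenyl]-3-[3,4,5-tris(benzyloxy)benzoyloxy]chroman-4-yl (4β, trans to the ester) bonded through C4 to C6 of (2R,3R)-5,7-bis(benzyloxy)-2-[3,4-bis(benzyloxy)phenyl]-8-bromochroman-3-yl 3,4,5-tris(benzyloxy)benzoate
Conditions: Me3SiOTf (0.2 equiv), 4 Å MS, CH2Cl2, −40 °C
Reagents that add atoms: none
Why: Lewis-acid-promoted Friedel–Crafts-type C4 arylation (the standard proanthocyanidin coupling): ionisation of the C4 ether gives a ring-A- and O1-stabilised cation shielded on the α face by the 3-O-acyl group, so the arene adds to the β face trans to C3–O (4β), and the C8 bromine leaves only C6 to attack.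

**Step 15**
Reactants: 22 protected dimer
Product: 23 CNP0169607.1, (−)-epiafzelechin 3-O-gallate-(4β→6)-(−)-epicatechin 3-O-gallate (upper unit 2R,3R,4S; lower unit 2R,3R)
Conditions: H2 (1 atm), Pd(OH)2/C, Et3N (1.2 equiv), THF/MeOH/H2O, rt
Reagents that add atoms: none
Why: Catalytic hydrogenolysis should remove the thirteen benzyl ethers and the aryl bromide in one operation without touching the gallate esters or any stereocentre.

**Compound list**
1 | 1,3-bis(benzyloxy)-5-bromobenzene | Brc1cc(OCc2ccccc2)cc(OCc2ccccc2)c1 | starting material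
2 | N-{[2-bromo-4,6-bis(benzyloxy)phenyl]methylidene}-N-methylmethanaminium chloride | C[N+](C)=Cc1c(Br)cc(OCc2ccccc2)cc1OCc1ccccc1.[Cl-] | intermediate (not isolated)
3 | 2-bromo-4,6-bis(benzyloxy)benzaldehyde | O=Cc1c(Br)cc(OCc2ccccc2)cc1OCc1ccccc1 | intermediate
4 | [2-bromo-4,6-bis(benzyloxy)phenyl]methanol | OCc1c(Br)cc(OCc2ccccc2)cc1OCc1ccccc1 | intermediate
5 | 1,5-bis(benzyloxy)-3-bromo-2-(bromomethyl)benzene | BrCc1c(Br)cc(OCc2ccccc2)cc1OCc1ccccc1 | intermediate
6 | 2-bromo-1-[4-(benzyloxy)phenyl]ethan-1-one | O=C(CBr)c1ccc(OCc2ccccc2)cc1 | starting material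
7 | 2-[4-(benzyloxy)phenyl]-2-oxoethyl formate | O=COCC(=O)c1ccc(OCc2ccccc2)cc1 | intermediate (not isolated)
8 | 1-[4-(benzyloxy)phenyl]-2-hydroxyethan-1-one | O=C(CO)c1ccc(OCc2ccccc2)cc1 | intermediate
9 | 2-[4-(benzyloxy)phenyl]-2-oxoethyl N,N-diethylcarbamate | CCN(CC)C(=O)OCC(=O)c1ccc(OCc2ccccc2)cc1 | intermediate
10 | rac-3-[2-bromo-4,6-bis(benzyloxy)phenyl]-1-[4-(benzyloxy)phenyl]-1-oxopropan-2-yl N,N-diethylcarbamate | CCN(CC)C(=O)OC(Cc1c(Br)cc(OCc2ccccc2)cc1OCc1ccccc1)C(=O)c1ccc(OCc2ccccc2)cc1 | intermediate (not isolated)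
11 | 5,7-bis(benzyloxy)-2-[4-(benzyloxy)phenyl]-4H-chromen-3-yl N,N-diethylcarbamate | CCN(CC)C(=O)OC1=C(c2ccc(OCc3ccccc3)cc2)Oc2cc(OCc3ccccc3)cc(OCc3ccccc3)c2C1 | intermediate
12 | lithium 5,7-bis(benzyloxy)-2-[4-(benzyloxy)phenyl]-4H-chromen-3-olate | [Li+].[O-]C1=C(c2ccc(OCc3ccccc3)cc2)Oc2cc(OCc3ccccc3)cc(OCc3ccccc3)c2C1 | intermediate (not isolated)
13 | rac-5,7-bis(benzyloxy)-2-[4-(benzyloxy)phenyl]chroman-3-one | O=C1Cc2c(OCc3ccccc3)cc(OCc3ccccc3)cc2OC1c1ccc(OCc2ccccc2)cc1 | intermediate
14 | (2R,3R)-5,7-bis(benzyloxy)-2-[4-(benzyloxy)phenyl]chroman-3-ol | O[C@@H]1Cc2c(OCc3ccccc3)cc(OCc3ccccc3)cc2O[C@@H]1c1ccc(OCc2ccccc2)cc1 | intermediate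
15 | (2R,3R,4S)-5,7-bis(benzyloxy)-2-[4-(benzyloxy)phenyl]-4-(2-ethoxyethoxy)chroman-3-ol | O[C@@H]1[C@@H](OCCOCC)c2c(OCc3ccccc3)cc(OCc3ccccc3)cc2O[C@@H]1c1ccc(OCc2ccccc2)cc1 | intermediate
16 | 3,4,5-tris(benzyloxy)benzoic acid | OC(=O)c1cc(OCc2ccccc2)c(OCc2ccccc2)c(OCc2ccccc2)c1 | starting material
17 | (2R,3R,4S)-5,7-bis(benzyloxy)-2-[4-(benzyloxy)phenyl]-4-(2-ethoxyethoxy)chroman-3-yl 3,4,5-tris(benzyloxy)benzoate | O=C(O[C@@H]1[C@@H](OCCOCC)c2c(OCc3ccccc3)cc(OCc3ccccc3)cc2O[C@@H]1c1ccc(OCc2ccccc2)cc1)c1cc(OCc2ccccc2)c(OCc2ccccc2)c(OCc2ccccc2)c1 | intermediate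
18 | (−)-epicatechin, (2R,3R) | O[C@@H]1Cc2c(O)cc(O)cc2O[C@@H]1c1ccc(O)c(O)c1 | starting material
19 | (2R,3R)-5,7-bis(benzyloxy)-2-[3,4-bis(benzyloxy)phenyl]chroman-3-ol | O[C@@H]1Cc2c(OCc3ccccc3)cc(OCc3ccccc3)cc2O[C@@H]1c1ccc(OCc2ccccc2)c(OCc2ccccc2)c1 | intermediate
20 | (2R,3R)-5,7-bis(benzyloxy)-2-[3,4-bis(benzyloxy)phenyl]-8-bromochroman-3-ol | O[C@@H]1Cc2c(OCc3ccccc3)cc(OCc3ccccc3)c(Br)c2O[C@@H]1c1ccc(OCc2ccccc2)c(OCc2ccccc2)c1 | intermediate
21 | (2R,3R)-5,7-bis(benzyloxy)-2-[3,4-bis(benzyloxy)phenyl]-8-bromochroman-3-yl 3,4,5-tris(benzyloxy)benzoate | O=C(O[C@@H]1Cc2c(OCc3ccccc3)cc(OCc3ccccc3)c(Br)c2O[C@@H]1c1ccc(OCc2ccccc2)c(OCc2ccccc2)c1)c1cc(OCc2ccccc2)c(OCc2ccccc2)c(OCc2ccccc2)c1 | intermediate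
22 | protected 4β→6 dimer (trideca-O-benzyl, 8-bromo on the lower unit, both 3-O-gallates in place) | O=C(O[C@@H]1[C@@H](c2c(OCc3ccccc3)c(Br)c3c(c2OCc2ccccc2)C[C@@H](OC(=O)c2cc(OCc4ccccc4)c(OCc4ccccc4)c(OCc4ccccc4)c2)[C@@H](c2ccc(OCc4ccccc4)c(OCc4ccccc4)c2)O3)c2c(OCc3ccccc3)cc(OCc3ccccc3)cc2O[C@@H]1c1ccc(OCc2ccccc2)cc1)c1cc(OCc2ccccc2)c(OCc2ccccc2)c(OCc2ccccc2)c1 | intermediate
23 | CNP0169607.1, (−)-epiafzelechin 3-O-gallate-(4β→6)-(−)-epicatechin 3-O-gallate | O=C(O[C@@H]1[C@@H](c2c(O)cc3c(c2O)C[C@@H](OC(=O)c2cc(O)c(O)c(O)c2)[C@@H](c2ccc(O)c(O)c2)O3)c2c(O)cc(O)cc2O[C@@H]1c1ccc(O)cc1)c1cc(O)c(O)c(O)c1 | target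

**Step count and risks**
Total steps: 15. Longest linear sequence: 10 steps (1, 2, 3, 6, 7, 8, 9, 10, 14, 15).

Steps most likely to fail:

1. Step 6 (proposed new method). The first stage may suffer O-alkylation or double alkylation. The second stage may stall because the sodium enolate prefers the chelated geometry that turns its oxygen away from the aryl bromide, or the carbamoyl group may shift at 80 °C. The fallback uses known reactions only and sets out from 9 and 5. Alkylation with LiN(SiMe3)2 at −78 °C is stopped at ketone 10, which is isolated. NaBH4 reduces it to the alcohol 3-[2-bromo-4,6-bis(benzyloxy)phenyl]-1-[4-(benzyloxy)phenyl]-1-hydroxypropan-2-yl N,N-diethylcarbamate F1. A palladium-catalysed intramolecular C–O coupling of the secondary alcohol with the aryl bromide (Pd(OAc)2, 2-(di-tert-butylphosphino)-1,1′-binaphthyl, Cs2CO3, toluene, 80 °C) closes ring C to 5,7-bis(benzyloxy)-2-[4-(benzyloxy)phenyl]chroman-3-yl N,N-diethylcarbamate F2. LiAlH4 removes the carbamate to give 5,7-bis(benzyloxy)-2-[4-(benzyloxy)phenyl]chroman-3-ol as a stereoisomer mixture F3, and Dess–Martin oxidation returns to the route at 13.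

2. Step 8. Racemisation at C2 may be too slow relative to reduction, facial discrimination by the catalyst may be poor on this ether-rich ketone, or the enolate may be oxidised by adventitious air. The fallback sets out from 13. Reduction with LiBH(s-Bu)3 at −78 °C (hydride trans to the C2 aryl group, as known for flavan-3-ones) gives racemic cis-5,7-bis(benzyloxy)-2-[4-(benzyloxy)phenyl]chroman-3-ol F4. Esterification with (S)-2-methoxy-2-phenylacetic acid (DCC, DMAP cat.) gives two diastereomers, the (2R,3R)-chromanyl (S)-2-methoxy-2-phenylacetate F5 and the (2S,3S)-chromanyl (S)-2-methoxy-2-phenylacetate F6, which are separated by chromatography. Methanolysis of F5 (K2CO3, MeOH/THF) returns to the route at 14.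

3. Step 14. Attack by the hindered, bromine-deactivated and acylated nucleophile at C6 may be slower than self-condensation of the cation with ring A of a second electrophile molecule, or than reversal of the coupling. The fallback sets out from 17 and 20. The more nucleophilic free alcohol 20 is coupled first (Me3SiOTf, 1 equiv, CH2Cl2, −40 °C, or TiCl4), giving the 4β→6 dimer with a free lower-unit 3-hydroxyl, the mono-gallate dodeca-O-benzyl 8-bromo dimer F7. The lower 3-OH is then esterified with 16 (EDC·HCl, DMAP), which returns to the route at 22.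

**Further compounds**
F1 | step 6 | 3-[2-bromo-4,6-bis(benzyloxy)phenyl]-1-[4-(benzyloxy)phenyl]-1-hydroxypropan-2-yl N,N-diethylcarbamate (diastereomer mixture, racemic) | CCN(CC)C(=O)OC(Cc1c(Br)cc(OCc2ccccc2)cc1OCc1ccccc1)C(O)c1ccc(OCc2ccccc2)cc1
F2 | step 6 | 5,7-bis(benzyloxy)-2-[4-(benzyloxy)phenyl]chroman-3-yl N,N-diethylcarbamate (cis/trans mixture, racemic) | CCN(CC)C(=O)OC1Cc2c(OCc3ccccc3)cc(OCc3ccccc3)cc2OC1c1ccc(OCc2ccccc2)cc1
F3 | step 6 | 5,7-bis(benzyloxy)-2-[4-(benzyloxy)phenyl]chroman-3-ol (cis/trans mixture, racemic) | OC1Cc2c(OCc3ccccc3)cc(OCc3ccccc3)cc2OC1c1ccc(OCc2ccccc2)cc1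
F4 | step 8 | racemic cis-5,7-bis(benzyloxy)-2-[4-(benzyloxy)phenyl]chroman-3-ol (relative configuration 2R*,3R*; one enantiomer drawn) | O[C@@H]1Cc2c(OCc3ccccc3)cc(OCc3ccccc3)cc2O[C@@H]1c1ccc(OCc2ccccc2)cc1
F5 | step 8 | (2R,3R)-5,7-bis(benzyloxy)-2-[4-(benzyloxy)phenyl]chroman-3-yl (S)-2-methoxy-2-phenylacetate | CO[C@H](C(=O)O[C@@H]1Cc2c(OCc3ccccc3)cc(OCc3ccccc3)cc2O[C@@H]1c1ccc(OCc2ccccc2)cc1)c1ccccc1
F6 | step 8 | (2S,3S)-5,7-bis(benzyloxy)-2-[4-(benzyloxy)phenyl]chroman-3-yl (S)-2-methoxy-2-phenylacetate | CO[C@H](C(=O)O[C@H]1Cc2c(OCc3ccccc3)cc(OCc3ccccc3)cc2O[C@H]1c1ccc(OCc2ccccc2)cc1)c1ccccc1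
F7 | step 14 | protected 4β→6 dimer with free lower-unit 3-hydroxyl (upper 3-O-gallate only, 8-bromo) | O=C(O[C@@H]1[C@@H](c2c(OCc3ccccc3)c(Br)c3c(c2OCc2ccccc2)C[C@@H](O)[C@@H](c2ccc(OCc4ccccc4)c(OCc4ccccc4)c2)O3)c2c(OCc3ccccc3)cc(OCc3ccccc3)cc2O[C@@H]1c1ccc(OCc2ccccc2)cc1)c1cc(OCc2ccccc2)c(OCc2ccccc2)c(OCc2ccccc2)c1
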